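**Retrosynthetic overview**
1. The target is a 2,4,6-trihydroxybenzophenone (phloroglucinol ring A, phenyl ring B) with a (2E,6R)-6-hydroxy-3,7-dimethylocta-2,7-dienyl chain on C3 of ring A. The strategy rests on the E-trisubstituted C2'=C3' olefin, which carries CH3 on C3' and the benzylic C1' methylene (bonded to C3 of ring A) on C2'.
2. Last disconnections: removal of three MOM ethers and one TBS ether, then the aryl–C(=O) bond, made by lithiation of ring A between two MOM ethers and acylation with a Weinreb benzamide.
3. Key disconnection: C3'–CH3 and C1'–C2' in one flask, leading back to terminal alkyne 7, Me3Al 13 and benzylic chloride 12 (syn methylalumination, then nickel-catalysed alkenyl–benzyl coupling).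
4. Enyne 7 comes from pent-4-yn-1-ol by oxidation, isopropenyl Grignard addition, oxidation, CBS reduction (sets C6' as R) and silylation; chloride 12 comes from 2,4,6-trihydroxybenzaldehyde by MOM protection, reduction and chlorination.
5. No ring is formed anywhere in the route; rings A and B are both bought.

Key step: step 9

Remark: isopropenylmagnesium bromide is taken as the commercial THF solution (it can equally be made from 2-bromopropene and Mg), and chloride 12 is assumed too ionisable to store, so steps 8 and 9 are run on the same day.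

**Route**

Step 1
Reactants: 1 pent-4-yn-1-ol
Product: 2 pent-4-ynal
Conditions: (COCl)2, DMSO, CH2Cl2, −78 °C; then Et3N, −78 → 0 °C
Reagents that add atoms: none
Why: Swern oxidation (activated-DMSO oxidation) should stop at the aldehyde without touching the terminal alkyne, and the volatile aldehyde is carried on as a concentrated solution.

Step 2
Reactants: 2 pent-4-ynal; 3 isopropenylmagnesium bromide
Product: 4 rac-2-methylhept-1-en-6-yn-3-ol
Conditions: 3 (1.1 equiv, 0.5 M in THF), THF, −78 → 0 °C; then H2O
Reagents that add atoms: none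
Why: Grignard 1,2-addition to the aldehyde at −78 °C should outrun deprotonation of the alkyne C–H, and the racemic carbinol is acceptable because step 3 erases the stereocentre.

Step 3
Reactants: 4 rac-2-methylhept-1-en-6-yn-3-ol
Product: 5 2-methylhept-1-en-6-yn-3-one
Conditions: Dess–Martin periodinane, CH2Cl2, 0 °C → rt
Reagents that add atoms: none
Why: Dess–Martin oxidation converts the secondary allylic alcohol into the isopropenyl ketone under near-neutral conditions, so the enone is not exposed to base that could cause conjugate addition or alkyne isomerisation.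

Step 4
Reactants: 5 2-methylhept-1-en-6-yn-3-one
Product: 6 (R)-2-methylhept-1-en-6-yn-3-ol
Conditions: (S)-1-methyl-3,3-diphenyltetrahydro-1H,3H-pyrrolo[1,2-c][1,3,2]oxazaborole ((S)-Me-CBS, 0.2 equiv), catecholborane (1.5 equiv), toluene, −78 °C; MeOH, then aqueous work-up
Reagents that add atoms: none
Why: Corey–Bakshi–Shibata reduction, in which the ketone binds the ring boron of the (S)-catalyst with the bulkier isopropenyl group turned away and hydride from nitrogen-bound catecholborane is delivered to the Si face, should set C3 (the later C6') as R, while catecholborane at −78 °C does not hydroborate the alkyne or the alkene.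

Step 5
Reactants: 6 (R)-2-methylhept-1-en-6-yn-3-ol
Product: 7 (R)-tert-butyldimethyl[(2-methylhept-1-en-6-yn-3-yl)oxy]silane
Conditions: TBSCl, imidazole, DMF, rt
Reagents that add atoms: tert-butyldimethylsilyl chloride, CC(C)(C)[Si](C)(C)Cl
Why: Imidazole-promoted O-silylation of the secondary allylic alcohol masks the only protic site before the organoaluminium and organolithium steps and does not affect the stereocentre.

Step 6
Reactants: 8 2,4,6-trihydroxybenzaldehyde
Product: 9 2,4,6-tris(methoxymethoxy)benzaldehyde
Conditions: NaH (3.6 equiv), MOMCl (3.6 equiv), DMF, 0 °C → rt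
Reagents that add atoms: chloromethyl methyl ether, COCCl
Why: Williamson O-alkylation of the three phenoxides, with NaH chosen so that the two hydroxyls hydrogen-bonded to the aldehyde are also fully deprotonated.

Step 7
Reactants: 9 2,4,6-tris(methoxymethoxy)benzaldehyde
Product: 10 [2,4,6-tris(methoxymethoxy)phenyl]methanol
Conditions: NaBH4, MeOH/THF, 0 °C
Reagents that add atoms: none
Why: NaBH4 reduction of the aryl aldehyde to the benzylic alcohol is chemoselective, the MOM acetals being inert to hydride and base.

Step 8
Reactants: 10 [2,4,6-tris(methoxymethoxy)phenyl]methanol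
Product: 12 2-(chloromethyl)-1,3,5-tris(methoxymethoxy)benzene, via benzylic mesylate 11 (not isolated)
Conditions: MsCl, Et3N, LiCl, THF, −20 → 0 °C; cold aq NaHCO3 wash, no chromatography, dried THF solution used at once
Reagents that add atoms: lithium chloride, [Li+].[Cl-]; methanesulfonyl chloride, CS(=O)(=O)Cl
Why: O-mesylation followed by in-flask SN displacement by chloride gives the benzylic chloride under basic conditions that spare the acid-labile MOM acetals, and the ionisable product is kept cold and in solution to suppress Friedel–Crafts self-alkylation.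

Step 9
Reactants: 7 (R)-tert-butyldimethyl[(2-methylhept-1-en-6-yn-3-yl)oxy]silane; 13 trimethylaluminium; 12 2-(chloromethyl)-1,3,5-tris(methoxymethoxy)benzene
Product: 15 tert-butyl{[(3R,6E)-2,6-dimethyl-8-[2,4,6-tris(methoxymethoxy)phenyl]octa-1,6-dien-3-yl]oxy}dimethylsilane, via alkenyldimethylalane 14 (not isolated)
Conditions: Me3Al (2 equiv), Cp2ZrCl2 (0.25 equiv), ClCH2CH2Cl, 0 °C → rt; volatiles and excess Me3Al removed in vacuo; then THF, 12 (0.9 equiv), Ni(PPh3)2Cl2 (5 mol%) reduced beforehand with n-BuLi (10 mol%), 0 °C → rt; aq potassium sodium tartrate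
Reagents that add atoms: none
Why: Cp2ZrCl2 and Me3Al form a cationic methylzirconocene–aluminate pair that adds CH3 and metal syn across the terminal alkyne of 7, methyl to the internal carbon (C3') and metal to the terminal carbon (C2'), and zirconium-to-aluminium exchange leaves the (E)-alkenyldimethylalane 14 (Negishi zirconium-catalysed carboalumination). Zerovalent nickel, made from Ni(PPh3)2Cl2 and n-BuLi, inserts into the benzylic C–Cl bond of 12, the alkenyl group passes from aluminium to nickel with retention, and reductive elimination forms the C1'–C2' bond; the closest known reaction type is the alkenylalane–benzylic chloride cross-coupling used for polyprenylated quinone precursors. No ring is closed and no stereocentre is created; the only stereochemical element set is the E geometry of the C2'=C3' olefin, which follows from syn addition plus retention in transmetalation and reductive elimination. The step needs regioselective methylalumination (secured by the unhindered terminal alkyne on an unbranched CH2 chain), reaction at the alkyne in preference to the 1,1-disubstituted isopropenyl olefin (this zirconocene does not carbometalate such alkenes at a useful rate at room temperature), and alkenyl in preference to methyl transfer to the benzyl–nickel species (favoured by the faster transfer of sp2 carbon and by stripping excess Me3Al before the coupling). The TBS ether and the C6' stereocentre are remote from every reacting atom and should pass through unchanged, and the MOM acetals of 12 should tolerate the alane once THF is the solvent.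

Step 10
Reactants: 15 tert-butyl{[(3R,6E)-2,6-dimethyl-8-[2,4,6-tris(methoxymethoxy)phenyl]octa-1,6-dien-3-yl]oxy}dimethylsilane; 16 N-methoxy-N-methylbenzamide
Product: 19 {3-[(2E,6R)-6-(tert-butyldimethylsilyloxy)-3,7-dimethylocta-2,7-dien-1-yl]-2,4,6-tris(methoxymethoxy)phenyl}(phenyl)methanone, via aryllithium 17 (not isolated), via lithium hemiaminal adduct 18 (not isolated)
Conditions: n-BuLi (1.1 equiv), THF, 0 °C, 1 h; then 16 (1.3 equiv), −78 → 0 °C; then H2O
Reagents that add atoms: none
Why: Directed ortho-metalation at the ring C–H flanked by two MOM ethers (the two remaining ring hydrogens are equivalent by symmetry) is followed by Weinreb ketone synthesis, in which the chelated tetrahedral adduct 18 survives until work-up and so prevents over-addition.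

Step 11
Reactants: 19 {3-[(2E,6R)-6-(tert-butyldimethylsilyloxy)-3,7-dimethylocta-2,7-dien-1-yl]-2,4,6-tris(methoxymethoxy)phenyl}(phenyl)methanone
Product: 20 {2,4,6-trihydroxy-3-[(2E,6R)-6-hydroxy-3,7-dimethylocta-2,7-dien-1-yl]phenyl}(phenyl)methanone
Conditions: HCl (about 0.5 M in MeOH), 0 °C → rt; neutralised with NaHCO3 as soon as the last MOM ether is gone
Reagents that add atoms: none
Why: Acid-catalysed acetal exchange of the three aryl MOM ethers with methanol and acid methanolysis of the secondary TBS ether unmask all four hydroxyls, and since no C–O bond at C6' is broken the R configuration is retained; dilute acid at or below room temperature is chosen to avoid addition of the ortho phenol to the C2'=C3' olefin.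

**Compound list**
1 | pent-4-yn-1-ol | C#CCCCO | starting material
2 | pent-4-ynal | C#CCCC=O | intermediate
3 | isopropenylmagnesium bromide | C=C(C)[Mg]Br | starting material
4 | rac-2-methylhept-1-en-6-yn-3-ol | C=C(C)C(O)CCC#C | intermediate
5 | 2-methylhept-1-en-6-yn-3-one | C=C(C)C(=O)CCC#C | intermediate
6 | (R)-2-methylhept-1-en-6-yn-3-ol | C=C(C)[C@H](O)CCC#C | intermediate
7 | (R)-tert-butyldimethyl[(2-methylhept-1-en-6-yn-3-yl)oxy]silane | C=C(C)[C@H](O[Si](C)(C)C(C)(C)C)CCC#C | intermediate
8 | 2,4,6-trihydroxybenzaldehyde | O=Cc1c(O)cc(O)cc1O | starting material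
9 | 2,4,6-tris(methoxymethoxy)benzaldehyde | O=Cc1c(OCOC)cc(OCOC)cc1OCOC | intermediate
10 | [2,4,6-tris(methoxymethoxy)phenyl]methanol | OCc1c(OCOC)cc(OCOC)cc1OCOC | intermediate
11 | [2,4,6-tris(methoxymethoxy)phenyl]methyl methanesulfonate | CS(=O)(=O)OCc1c(OCOC)cc(OCOC)cc1OCOC | intermediate (not isolated)
12 | 2-(chloromethyl)-1,3,5-tris(methoxymethoxy)benzene | ClCc1c(OCOC)cc(OCOC)cc1OCOC | intermediate
13 | trimethylaluminium | C[Al](C)C | starting material
14 | [(1E,5R)-5-(tert-butyldimethylsilyloxy)-2,6-dimethylhepta-1,6-dien-1-yl]dimethylalane | C=C(C)[C@H](O[Si](C)(C)C(C)(C)C)CC/C(C)=C/[Al](C)C | intermediate (not isolated)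
15 | tert-butyl{[(3R,6E)-2,6-dimethyl-8-[2,4,6-tris(methoxymethoxy)phenyl]octa-1,6-dien-3-yl]oxy}dimethylsilane | C=C(C)[C@H](O[Si](C)(C)C(C)(C)C)CC/C(C)=C/Cc1c(OCOC)cc(OCOC)cc1OCOC | intermediate
16 | N-methoxy-N-methylbenzamide | CON(C)C(=O)c1ccccc1 | starting material
17 | {3-[(2E,6R)-6-(tert-butyldimethylsilyloxy)-3,7-dimethylocta-2,7-dien-1-yl]-2,4,6-tris(methoxymethoxy)phenyl}lithium | C=C(C)[C@H](O[Si](C)(C)C(C)(C)C)CC/C(C)=C/Cc1c(OCOC)cc(OCOC)c([Li])c1OCOC | intermediate (not isolated)
18 | lithium alkoxide of the tetrahedral adduct of 17 and 16 (N-methoxy-N-methyl hemiaminal, both configurations at the new carbon) | C=C(C)[C@H](O[Si](C)(C)C(C)(C)C)CC/C(C)=C/Cc1c(OCOC)cc(OCOC)c(C(O[Li])(N(C)OC)c2ccccc2)c1OCOC | intermediate (not isolated)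
19 | {3-[(2E,6R)-6-(tert-butyldimethylsilyloxy)-3,7-dimethylocta-2,7-dien-1-yl]-2,4,6-tris(methoxymethoxy)phenyl}(phenyl)methanone | C=C(C)[C@H](O[Si](C)(C)C(C)(C)C)CC/C(C)=C/Cc1c(OCOC)cc(OCOC)c(C(=O)c2ccccc2)c1OCOC | intermediate
20 | {2,4,6-trihydroxy-3-[(2E,6R)-6-hydroxy-3,7-dimethylocta-2,7-dien-1-yl]phenyl}(phenyl)methanone | C=C(C)[C@H](O)CC/C(C)=C/Cc1c(O)cc(O)c(C(=O)c2ccccc2)c1O | target

**Step count**
Total: 11 steps. Longest linear sequence: 8 steps (steps 1–5, then 9, 10, 11); the aryl branch (steps 6–8) joins at step 9.

**Steps most likely to fail**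

Step 9 (together with the handling of chloride 12 from step 8). The trioxygenated benzylic chloride may ionise and alkylate another ring A before nickel inserts. The benzyl–nickel species may also homocouple, or methyl may transfer from aluminium in place of the alkenyl group. The fallback reverses the polarity, making the side chain the electrophile and ring A the nucleophile. It sets out from alane 14 (made from 7 and 13 as in the first stage of step 9) and comes back at 15.
- n-BuLi (1 equiv, −78 °C) turns 14 into lithium butyl[(1E,5R)-5-(tert-butyldimethylsilyloxy)-2,6-dimethylhepta-1,6-dien-1-yl]dimethylaluminate F1.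
- F1 adds to paraformaldehyde (THF, rt) with retention of geometry to give (2E,6R)-6-(tert-butyldimethylsilyloxy)-3,7-dimethylocta-2,7-dien-1-ol F2.
- PPh3/CBr4 (CH2Cl2, 0 °C, Appel reaction) converts F2 into tert-butyl{[(3R,6E)-8-bromo-2,6-dimethylocta-1,6-dien-3-yl]oxy}dimethylsilane F3.
- Separately, commercial benzene-1,3,5-triol is converted (NaH, MOMCl, DMF) into 1,3,5-tris(methoxymethoxy)benzene F4, which is lithiated (n-BuLi, THF, 0 °C) to [2,4,6-tris(methoxymethoxy)phenyl]lithium F5.
- F5 is alkylated with F3 in the presence of catalytic CuI (−78 → 0 °C); SN2 substitution at the primary allylic carbon keeps the E olefin and gives 15.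
Steps 6 to 8 are then not needed, and the route resumes at step 10.

Step 11. Under Brønsted acid the ortho phenol may add to the C2'=C3' olefin (chroman formation) and the C6' allylic alcohol may ionise. The MOM ether para to the benzoyl group may also be slow enough to cleave that forcing is needed. The fallback separates the two deprotections and avoids protic acid; it sets out from 19 and comes back at 20.
- TMSOTf with 2,2'-bipyridyl (MeCN, 0 °C → rt) converts the aryl MOM ethers into aryl silyl ethers, giving {3-[(2E,6R)-6-(tert-butyldimethylsilyloxy)-3,7-dimethylocta-2,7-dien-1-yl]-2,4,6-tris(trimethylsilyloxy)phenyl}(phenyl)methanone F6.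
- Water added to the same flask hydrolyses F6 to {3-[(2E,6R)-6-(tert-butyldimethylsilyloxy)-3,7-dimethylocta-2,7-dien-1-yl]-2,4,6-trihydroxyphenyl}(phenyl)methanone F7, with the aliphatic TBS ether intact.
- HF·pyridine (THF/pyridine, 0 °C) then removes the TBS group to give 20.

Step 10. n-BuLi may deprotonate the doubly activated benzylic–allylic C1' methylene in competition with the ring C–H, giving mixtures after acylation. The fallback generates the same aryllithium by halogen–metal exchange in place of deprotonation; it sets out from 15 and comes back at 17.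
- NBS (1.0 equiv, CH2Cl2, −78 → −40 °C, dark) should brominate the very electron-rich ring A in preference to the olefins, giving tert-butyl{[(3R,6E)-8-[3-bromo-2,4,6-tris(methoxymethoxy)phenyl]-2,6-dimethylocta-1,6-dien-3-yl]oxy}dimethylsilane F8.
- t-BuLi (2 equiv, THF, −78 °C) effects bromine–lithium exchange faster than any C–H deprotonation and gives 17, which is acylated with 16 as in step 10.

**Further compounds**
F1 | step 9 | lithium butyl[(1E,5R)-5-(tert-butyldimethylsilyloxy)-2,6-dimethylhepta-1,6-dien-1-yl]dimethylaluminate | [Li+].C=C(C)[C@H](O[Si](C)(C)C(C)(C)C)CC/C(C)=C/[Al-](C)(C)CCCC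
F2 | step 9 | (2E,6R)-6-(tert-butyldimethylsilyloxy)-3,7-dimethylocta-2,7-dien-1-ol | C=C(C)[C@H](O[Si](C)(C)C(C)(C)C)CC/C(C)=C/CO
F3 | step 9 | tert-butyl{[(3R,6E)-8-bromo-2,6-dimethylocta-1,6-dien-3-yl]oxy}dimethylsilane | C=C(C)[C@H](O[Si](C)(C)C(C)(C)C)CC/C(C)=C/CBr
F4 | step 9 | 1,3,5-tris(methoxymethoxy)benzene | COCOc1cc(OCOC)cc(OCOC)c1
F5 | step 9 | [2,4,6-tris(methoxymethoxy)phenyl]lithium | [Li]c1c(OCOC)cc(OCOC)cc1OCOC
F6 | step 11 | {3-[(2E,6R)-6-(tert-butyldimethylsilyloxy)-3,7-dimethylocta-2,7-dien-1-yl]-2,4,6-tris(trimethylsilyloxy)phenyl}(phenyl)methanone | C=C(C)[C@H](O[Si](C)(C)C(C)(C)C)CC/C(C)=C/Cc1c(O[Si](C)(C)C)cc(O[Si](C)(C)C)c(C(=O)c2ccccc2)c1O[Si](C)(C)C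
F7 | step 11 | {3-[(2E,6R)-6-(tert-butyldimethylsilyloxy)-3,7-dimethylocta-2,7-dien-1-yl]-2,4,6-trihydroxyphenyl}(phenyl)methanone | C=C(C)[C@H](O[Si](C)(C)C(C)(C)C)CC/C(C)=C/Cc1c(O)cc(O)c(C(=O)c2ccccc2)c1O
F8 | step 10 | tert-butyl{[(3R,6E)-8-[3-bromo-2,4,6-tris(methoxymethoxy)phenyl]-2,6-dimethylocta-1,6-dien-3-yl]oxy}dimethylsilane | C=C(C)[C@H](O[Si](C)(C)C(C)(C)C)CC/C(C)=C/Cc1c(OCOC)cc(OCOC)c(Br)c1OCOC
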